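Whatever forms it passes through, the catalyst charged stays one fixed total, so a flask's pace can be compared per unit of that total.

| setting | autumn | midnight | dawn | grey | violet | blue | green | amber |
|---|---|---|---|---|---|---|---|---|
| substrate | 2.7 mM | 13 mM | 10 mM | 5.0 mM | 15 mM | 3.0 mM | 3.0 mM | 10 mM |
| coupling partner | 12 mM | 12 mM | 12 mM | 12.0 mM | 12.0 mM | 50.0 mM | 25.0 mM | 12.0 mM |
| free catalyst | 20 µM | 20 µM | 40 µM | 60 µM | 80 µM | 20 µM | 20 µM | 20 µM |
| remark | run made earlier | run made earlier | run made earlier |  |  |  |  |  |
| time |  |  |  | 10 h | 10 h | 10 h | 10 h | 10 h |

| run | time / h | target / % |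
|---|---|---|
| autumn | 0.500 | 0.5 |
| autumn | 1.33 | 3.7 |
| autumn | 3.00 | 8.9 |
| autumn | 8.00 | 19.9 |
| midnight | 0.500 | 0.7 |
| midnight | 1.33 | 3.0 |
| midnight | 3.00 | 5.5 |
| midnight | 8.00 | 11.3 |
| dawn | 0.500 | 1.2 |
| dawn | 1.33 | 6.1 |
| dawn | 3.00 | 9.3 |
| dawn | 8.00 | 25.3 |

(scatter of a reading: 1 percentage point)

- all flasks from highest to lowest amount of target, in percent of the substrate charged, at 10 h (grey / violet / blue / green / amber)
- the same order at 40 h (grey / violet / blue / green / amber)
- the amount of target, in percent of the substrate charged of the flask you put first, at 10 h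
- the amount of target, in percent of the substrate charged of the flask you put last, at 10 h



Q. What do you read from the runs?

A. The clearance: the natural log of substrate charged over substrate left, divided by time, reading target as substrate gone. It is a pseudo-first-order constant, the mean of the curve in one number. Autumn gives 0.0277 h⁻¹ at 8.00 h.

Q. Is a mean honest here?

A. Autumn at 3.00 h gives 0.0311 h⁻¹, and a scatter of 1 percentage point on a reading of 8.9% covers that gap.

Q. Does the clearance depend on the charge?

A. Yes. Midnight, with more substrate than autumn, gives 0.0150 h⁻¹, less than autumn. Dawn's clearance, scaled down to 20 µM of free catalyst, is 0.0182 h⁻¹, which lies between them, as dawn's substrate charge does. So I scale clearance with [free catalyst] and choose the run nearest in [substrate].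

Q. Then amber?

A. Dawn's halved clearance gives amber 16.7% at 10 h.

Q. And blue? The coupling partner was never varied.

A. That is the weak spot. Taking first order in [coupling partner], autumn's clearance gives blue 68.5%, and I hold that as my figure with the least trust. Green gets 43.9% the same way.

Q. Grey and violet?

A. Grey, on autumn's clearance tripled, gets 56.5%, on the high side given its larger substrate charge than autumn's. Violet, on midnight's scaled, gets 45.1%, more than green's figure. My order at 10 h is blue, grey, violet, green, amber.

Q. At 40 h?

A. Violet holds less coupling partner than substrate, so, taking one partner per target, the partner is its limiting reagent and caps it at 80.0%. Green reckons to 90.1%, above that cap, so green passes violet. Amber reckons to 51.7%, less than both. My order at 40 h is blue, grey, green, violet, amber.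

The forecast gives blue > grey > violet > green > amber, then blue > grey > green > violet > amber, with 70% and 16.5% against my 68.5% and 16.7%, and notes that “The partner was never varied”.

Blue comes first at 55.6% and amber last at 17.6%, in the orders blue > grey > violet > green > amber and blue > grey > green > violet > amber.

    substrate + free catalyst ⇌ catalyst intermediate A (K = 47.0 M⁻¹, k = 3.59 M⁻¹ s⁻¹)
    coupling partner + catalyst intermediate A ⇌ catalyst intermediate B (K = 30.3 M⁻¹, k = 2.49 M⁻¹ s⁻¹)
    catalyst intermediate B → by-product + catalyst intermediate C (k = 0.0429 s⁻¹)
    catalyst intermediate C → free catalyst + target (k = 1.44 s⁻¹)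
    catalyst intermediate C → spent catalyst (k = 7.25 × 10⁻⁶ s⁻¹)

Blue still held 96.7% of its coupling partner at 10.0 h. Its clearance, read from the result, is 0.0813 h⁻¹, which is 2.94 times autumn's, on a partner charge 4.17 times autumn's. Scaled to 0.034 mM of free catalyst, that clearance puts the neighbour of blue at 74.9%, and that flask stood at 75.5%.

(All runs were computed for an exercise; scatter was added.)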